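**Retrosynthetic overview**

1. The target is a tetrahydrofuran, ring atoms O1, C2, C3, C4, C5: C2 aryl trans to C3–CH2OH, C3/C4 trans, C4–CH2OH cis to C5 aryl, aryl groups 2,5-cis. The plan rests on reading C5(aryl)–C4(CH2O)–C3 as the opened form of a trans-2-aryl-3-(silyloxymethyl)cyclopropane-1,1-diester, and O1–C2 as the C=O of an O-protected vanillin.
2. Endgame, read backwards: ArO–Bn hydrogenolysis, Si–O cleavage, LiAlH4 (C3 ester to CH2OH, pivalate off), and the C3 monoester from the C3 gem-diester by dealkoxycarbonylation and thermodynamic epimerisation.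
3. Key disconnection: O1–C5 and C2–C3, made together in a Sn(OTf)2-catalysed [3+2] annulation of cyclopropane 6 with aldehyde 8.
4. Cyclopropane 6 comes from O-pivaloylconiferaldehyde and dimethyl bromomalonate by an aminocatalytic Michael-initiated ring closure, then reduction and silylation.
5. Ring order: cyclopropane (step 2), then the tetrahydrofuran (step 5), the only ring of the target that the route builds.

Key step: step 5

Remark on the chemistry: the (S)-configured diphenylprolinol silyl ether is taken to deliver the malonate to the C-β face remote from its CPh2(OSiMe3) group, as is general for β-aryl enals; this gives the (2S,3R) cyclopropane needed here.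

Remark on the chemistry: the primary alcohol is carried as its triisopropylsilyl ether, because chloride in hot wet DMSO (step 6) can strip a tert-butyldimethylsilyl ether, and a free CH2OH at C4 would lactonise onto a cis ester at C3 and fix the wrong C3 configuration.

**Route**

Step 1
Reactants: 1 coniferaldehyde [(E)-3-(4-hydroxy-3-methoxyphenyl)prop-2-enal]
Product: 2 2-methoxy-4-[(E)-3-oxoprop-1-en-1-yl]phenyl 2,2-dimethylpropanoate (O-pivaloylconiferaldehyde)
Conditions: PivCl, Et3N, DMAP (cat.), CH2Cl2, 0 °C to rt
Reagents that add atoms: pivaloyl chloride, CC(C)(C)C(Cl)=O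
Why: DMAP-catalysed O-acylation of the phenol leaves the enal untouched, and the hindered, electron-withdrawing pivalate is chosen because it resists the secondary-amine catalyst of step 2 and later damps the donor strength of the aryl ring.

Step 2
Reactants: 2 O-pivaloylconiferaldehyde; 3 dimethyl bromomalonate
Product: 4 dimethyl (2S,3R)-3-formyl-2-[3-methoxy-4-(pivaloyloxy)phenyl]cyclopropane-1,1-dicarboxylate (aryl and formyl trans)
Conditions: (S)-α,α-diphenylprolinol trimethylsilyl ether (20 mol%), 2,6-lutidine (1.1 equiv), CH2Cl2, 0 °C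
Reagents that add atoms: none
Why: Aminocatalytic Michael-initiated ring closure (iminium, then enamine activation), in which the malonate adds to C-β of the (E)-iminium ion on the face remote from the CPh2(OSiMe3) group of the (S)-catalyst and so sets the aryl-bearing carbon (2S), after which the enamine displaces bromide in a 3-exo-tet alkylation that places the formyl group trans to the aryl group (3R).

Step 3
Reactants: 4 dimethyl (2S,3R)-3-formyl-2-[3-methoxy-4-(pivaloyloxy)phenyl]cyclopropane-1,1-dicarboxylate
Product: 6 dimethyl (2S,3R)-2-[3-methoxy-4-(pivaloyloxy)phenyl]-3-{[(triisopropylsilyl)oxy]methyl}cyclopropane-1,1-dicarboxylate, via hydroxymethylcyclopropane diester 5 (not isolated)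
Conditions: NaBH4, MeOH–CH2Cl2, −20 °C, pH 7 work-up; crude 5, TIPSOTf, 2,6-lutidine, CH2Cl2, −78 to 0 °C
Reagents that add atoms: triisopropylsilyl trifluoromethanesulfonate, CC(C)[Si](OS(=O)(=O)C(F)(F)F)(C(C)C)C(C)C
Why: Chemoselective NaBH4 reduction of the aldehyde (the methyl esters and the aryl pivalate are not reduced at −20 °C) is followed at once by O-silylation with the silyl triflate, which at −78 °C should outrun lactonisation of 5 onto the cis ester, and no stereocentre is involved.

Step 4
Reactants: 7 vanillin (4-hydroxy-3-methoxybenzaldehyde)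
Product: 8 4-(benzyloxy)-3-methoxybenzaldehyde
Conditions: BnBr, K2CO3, DMF, rt
Reagents that add atoms: benzyl bromide, BrCc1ccccc1
Why: Williamson etherification of the phenoxide with a benzylic bromide, with the aldehyde unaffected.

Step 5
Reactants: 6 dimethyl (2S,3R)-2-[3-methoxy-4-(pivaloyloxy)phenyl]-3-{[(triisopropylsilyl)oxy]methyl}cyclopropane-1,1-dicarboxylate; 8 4-(benzyloxy)-3-methoxybenzaldehyde
Product: 9 dimethyl (2R,4R,5R)-2-[4-(benzyloxy)-3-methoxyphenyl]-5-[3-methoxy-4-(pivaloyloxy)phenyl]-4-{[(triisopropylsilyl)oxy]methyl}oxolane-3,3-dicarboxylate (2,5-cis and 4,5-cis)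
Conditions: 8 (2 equiv), Sn(OTf)2 (10 mol%), CH2Cl2, 0 °C to rt; Et3N quench once 6 is consumed
Reagents that add atoms: none
Why: Divalent tin triflate chelates the geminal diester and polarises the C1–C2 bond of 6; the carbonyl oxygen of 8 displaces the malonate carbon at the aryl-bearing carbon from the rear (SN2-like, forming O1–C5), and the tin malonate enolate then adds to the (E)-O-alkyl oxocarbenium carbon (forming C2–C3), which is the known Lewis-acid-catalysed formal [3+2] annulation of 2-arylcyclopropane-1,1-diesters with aldehydes. The tetrahydrofuran ring closes in the second event, an aldol-type 5-(enolexo)-endo-trig attack, feasible because the nucleophile is an exocyclic enolate and the cation is held only by the flexible C5–O1 single bond. C5 is controlled by the cyclopropane: inversion turns the trans aryl/CH2OSi relation of 6 into the 4,5-cis relation (5R), while C4 is carried through unchanged. C2 is controlled by an envelope transition state with both aryl groups pseudoequatorial, which gives the 2,5-cis ring. The step needs a stereospecific, non-ionising opening at the benzylic carbon and not at the CH2OSi-bearing one: the 4-pivaloyloxy group brings the donor strength of the aryl ring down to about that of phenyl so that a free benzylic cation does not form, the aryl group directs the nucleophile to its own carbon, and the electron-rich aldehyde in excess is a good nucleophile. The bulky triisopropylsilyl ether is a poor ligand for tin and should survive the catalytic Lewis acid.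

Step 6
Reactants: 9 dimethyl (2R,4R,5R)-2-[4-(benzyloxy)-3-methoxyphenyl]-5-[3-methoxy-4-(pivaloyloxy)phenyl]-4-{[(triisopropylsilyl)oxy]methyl}oxolane-3,3-dicarboxylate
Product: 11 methyl (2S,3S,4R,5R)-2-[4-(benzyloxy)-3-methoxyphenyl]-5-[3-methoxy-4-(pivaloyloxy)phenyl]-4-{[(triisopropylsilyl)oxy]methyl}oxolane-3-carboxylate (ester trans to the C2 aryl and to the C4 CH2OSi group), via all-cis monoester 10 (not isolated)
Conditions: LiCl (3 equiv), H2O (2 equiv), DMSO, 140 °C; extractive work-up; DBU (2 equiv), toluene, 90 °C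
Reagents that add atoms: none
Why: Krapcho dealkoxycarbonylation (SN2 demethylation by chloride, loss of CO2, protonation of the ester enolate, expected mainly on the open face to give 10) is followed by amidine-base epimerisation through the ester enolate, which under thermodynamic control places the C3 ester trans to both of its cis-disposed neighbours, while C2, C4 and C5 carry no acidic hydrogen and the non-nucleophilic DBU leaves the pivalate in place.

Step 7
Reactants: 11 methyl (2S,3S,4R,5R)-2-[4-(benzyloxy)-3-methoxyphenyl]-5-[3-methoxy-4-(pivaloyloxy)phenyl]-4-{[(triisopropylsilyl)oxy]methyl}oxolane-3-carboxylate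
Product: 12 {(2S,3R,4R,5R)-2-[4-(benzyloxy)-3-methoxyphenyl]-5-(4-hydroxy-3-methoxyphenyl)-4-{[(triisopropylsilyl)oxy]methyl}oxolan-3-yl}methanol
Conditions: LiAlH4, THF, 0 °C to rt; Rochelle salt work-up
Reagents that add atoms: none
Why: Hydride reduction of the methyl ester to the primary alcohol with concomitant reductive cleavage of the aryl pivalate, the silyl ether, the benzyl ether and the ring ether being inert to LiAlH4 and no stereocentre being touched.

Step 8
Reactants: 12 {(2S,3R,4R,5R)-2-[4-(benzyloxy)-3-methoxyphenyl]-5-(4-hydroxy-3-methoxyphenyl)-4-{[(triisopropylsilyl)oxy]methyl}oxolan-3-yl}methanol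
Product: 13 [(2S,3R,4R,5R)-2-[4-(benzyloxy)-3-methoxyphenyl]-5-(4-hydroxy-3-methoxyphenyl)oxolane-3,4-diyl]dimethanol
Conditions: TBAF, AcOH (1:1), THF, rt to 40 °C
Reagents that add atoms: none
Why: Fluoride-induced Si–O cleavage driven by the Si–F bond, with the acetic acid buffer keeping the free phenol protonated so that the C5–O1 bond para to it is not opened through a quinone methide.

Step 9
Reactants: 13 [(2S,3R,4R,5R)-2-[4-(benzyloxy)-3-methoxyphenyl]-5-(4-hydroxy-3-methoxyphenyl)oxolane-3,4-diyl]dimethanol
Product: 14 [(2S,3R,4R,5R)-2,5-bis(4-hydroxy-3-methoxyphenyl)oxolane-3,4-diyl]dimethanol (target)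
Conditions: H2 (1 atm), 10% Pd/C, EtOAc, rt
Reagents that add atoms: none
Why: Hydrogenolysis of the aryl benzyl ether on Pd/C, which under neutral conditions at 1 atm should be much faster than cleavage of the ring's dialkyl benzylic C–O bonds, frees the second phenol without touching a stereocentre.

**Compound list**

1 | coniferaldehyde, (E)-3-(4-hydroxy-3-methoxyphenyl)prop-2-enal | COc1cc(/C=C/C=O)ccc1O | starting material
2 | 2-methoxy-4-[(E)-3-oxoprop-1-en-1-yl]phenyl 2,2-dimethylpropanoate | COc1cc(/C=C/C=O)ccc1OC(=O)C(C)(C)C | intermediate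
3 | dimethyl bromomalonate | COC(=O)C(Br)C(=O)OC | starting material
4 | dimethyl (2S,3R)-3-formyl-2-[3-methoxy-4-(pivaloyloxy)phenyl]cyclopropane-1,1-dicarboxylate | COC(=O)C1(C(=O)OC)[C@H](c2ccc(OC(=O)C(C)(C)C)c(OC)c2)[C@H]1C=O | intermediate
5 | dimethyl (2S,3R)-3-(hydroxymethyl)-2-[3-methoxy-4-(pivaloyloxy)phenyl]cyclopropane-1,1-dicarboxylate (hydroxymethylcyclopropane diester, not isolated) | COC(=O)C1(C(=O)OC)[C@H](c2ccc(OC(=O)C(C)(C)C)c(OC)c2)[C@H]1CO | intermediate
6 | dimethyl (2S,3R)-2-[3-methoxy-4-(pivaloyloxy)phenyl]-3-{[(triisopropylsilyl)oxy]methyl}cyclopropane-1,1-dicarboxylate | COC(=O)C1(C(=O)OC)[C@H](c2ccc(OC(=O)C(C)(C)C)c(OC)c2)[C@H]1CO[Si](C(C)C)(C(C)C)C(C)C | intermediate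
7 | vanillin | COc1cc(C=O)ccc1O | starting material
8 | 4-(benzyloxy)-3-methoxybenzaldehyde | COc1cc(C=O)ccc1OCc1ccccc1 | intermediate
9 | dimethyl (2R,4R,5R)-2-[4-(benzyloxy)-3-methoxyphenyl]-5-[3-methoxy-4-(pivaloyloxy)phenyl]-4-{[(triisopropylsilyl)oxy]methyl}oxolane-3,3-dicarboxylate | COc1cc([C@H]2O[C@@H](c3ccc(OC(=O)C(C)(C)C)c(OC)c3)[C@@H](CO[Si](C(C)C)(C(C)C)C(C)C)C2(C(=O)OC)C(=O)OC)ccc1OCc1ccccc1 | intermediate
10 | methyl (2S,3R,4R,5R)-2-[4-(benzyloxy)-3-methoxyphenyl]-5-[3-methoxy-4-(pivaloyloxy)phenyl]-4-{[(triisopropylsilyl)oxy]methyl}oxolane-3-carboxylate (all-cis monoester, not isolated) | COc1cc([C@H]2O[C@@H](c3ccc(OC(=O)C(C)(C)C)c(OC)c3)[C@@H](CO[Si](C(C)C)(C(C)C)C(C)C)[C@H]2C(=O)OC)ccc1OCc1ccccc1 | intermediate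
11 | methyl (2S,3S,4R,5R)-2-[4-(benzyloxy)-3-methoxyphenyl]-5-[3-methoxy-4-(pivaloyloxy)phenyl]-4-{[(triisopropylsilyl)oxy]methyl}oxolane-3-carboxylate | COc1cc([C@H]2O[C@@H](c3ccc(OC(=O)C(C)(C)C)c(OC)c3)[C@@H](CO[Si](C(C)C)(C(C)C)C(C)C)[C@@H]2C(=O)OC)ccc1OCc1ccccc1 | intermediate
12 | {(2S,3R,4R,5R)-2-[4-(benzyloxy)-3-methoxyphenyl]-5-(4-hydroxy-3-methoxyphenyl)-4-{[(triisopropylsilyl)oxy]methyl}oxolan-3-yl}methanol | COc1cc([C@H]2O[C@@H](c3ccc(O)c(OC)c3)[C@@H](CO[Si](C(C)C)(C(C)C)C(C)C)[C@@H]2CO)ccc1OCc1ccccc1 | intermediate
13 | [(2S,3R,4R,5R)-2-[4-(benzyloxy)-3-methoxyphenyl]-5-(4-hydroxy-3-methoxyphenyl)oxolane-3,4-diyl]dimethanol | COc1cc([C@H]2O[C@@H](c3ccc(O)c(OC)c3)[C@@H](CO)[C@@H]2CO)ccc1OCc1ccccc1 | intermediate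
14 | [(2S,3R,4R,5R)-2,5-bis(4-hydroxy-3-methoxyphenyl)oxolane-3,4-diyl]dimethanol | COc1cc([C@H]2O[C@@H](c3ccc(O)c(OC)c3)[C@@H](CO)[C@@H]2CO)ccc1O | target

**Step count**

Total: 9 steps. Longest linear sequence: 8 steps (steps 1, 2, 3, 5, 6, 7, 8, 9); step 4 is a one-step side branch.

**Steps most likely to fail**

Step 5 (key annulation). The activated cyclopropane may ionise to an open benzylic zwitterion before the aldehyde attacks, which would erode the C4/C5 relation and the enantiopurity. The Lewis acid may also reopen the product at C2 on long exposure, with drift towards the 2,5-trans ring. The fallback separates the two bond formations; it sets out from 6 and 8 and comes back at 9. Aldehyde 8 would be reduced (NaBH4, MeOH) to [4-(benzyloxy)-3-methoxyphenyl]methanol F1. This alcohol is a far better nucleophile than a carbonyl oxygen and would open 6 at the aryl-bearing carbon with inversion under Cu(OTf)2 catalysis (CH2Cl2, rt). The product would be the ring-opened benzylic ether dimethyl 2-[(1R,2R)-1-{[4-(benzyloxy)-3-methoxyphenyl]methoxy}-1-[3-methoxy-4-(pivaloyloxy)phenyl]-3-[(triisopropylsilyl)oxy]propan-2-yl]propanedioate F2. Oxidation of its electron-rich ArCH2–O position with DDQ (Cu(OTf)2 cat., 4 Å molecular sieves, CH2Cl2) would generate the same O-alkyl oxocarbenium ion as the annulation, and capture by the malonate would close C2–C3 to give 9.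

Step 6 (dealkoxycarbonylation and C3 equilibration). In the hot medium, which becomes basic as the reaction proceeds, the aryl pivalate or the silyl ether may be hydrolysed. A phenoxide could then open the C5–O1 bond through a quinone methide, and a free CH2OH could lactonise onto the C3 ester; equilibration at C3 may also stay incomplete. The fallback removes the ester in two base-free stages; it sets out from 9 and returns at 11. LiI in refluxing EtOAc would cleave one ester methyl group by SN2 attack and, after acidification, give the half-acid (2R,4R,5R)-2-[4-(benzyloxy)-3-methoxyphenyl]-3-(methoxycarbonyl)-5-[3-methoxy-4-(pivaloyloxy)phenyl]-4-{[(triisopropylsilyl)oxy]methyl}oxolane-3-carboxylic acid F3 (mixture at C3). This would lose CO2 on warming in toluene with a little pyridine (100 °C), and the crude monoester would be equilibrated with DBU as in step 6 to give 11.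

Step 2 (aminocatalytic cyclopropanation). The bromomalonate may N-alkylate the secondary-amine catalyst, and the base may reopen the formylcyclopropane, so that conversion stalls or the enantiopurity erodes. The fallback separates conjugate addition from ring closure; it sets out from 2 and returns at 4. Dimethyl malonate, which is not an alkylating agent, would be added to 2 with the same (S)-catalyst (EtOH, 0 °C) to give dimethyl 2-[(1R)-1-[3-methoxy-4-(pivaloyloxy)phenyl]-3-oxopropyl]propanedioate F4. Oxidative ring closure with I2 and DBU (THF, 0 °C; halogenation at the malonate carbon, then 3-exo-tet alkylation by the aldehyde enolate, trans as in step 2) would then give 4 without the chiral amine being exposed to a bromomalonate.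

**Further compounds**

F1 | step 5 | [4-(benzyloxy)-3-methoxyphenyl]methanol | COc1cc(CO)ccc1OCc1ccccc1
F2 | step 5 | dimethyl 2-[(1R,2R)-1-{[4-(benzyloxy)-3-methoxyphenyl]methoxy}-1-[3-methoxy-4-(pivaloyloxy)phenyl]-3-[(triisopropylsilyl)oxy]propan-2-yl]propanedioate | COc1cc(CO[C@@H](c2ccc(OC(=O)C(C)(C)C)c(OC)c2)[C@@H](CO[Si](C(C)C)(C(C)C)C(C)C)C(C(=O)OC)C(=O)OC)ccc1OCc1ccccc1
F3 | step 6 | (2R,4R,5R)-2-[4-(benzyloxy)-3-methoxyphenyl]-3-(methoxycarbonyl)-5-[3-methoxy-4-(pivaloyloxy)phenyl]-4-{[(triisopropylsilyl)oxy]methyl}oxolane-3-carboxylic acid (mixture at C3) | COc1cc([C@H]2O[C@@H](c3ccc(OC(=O)C(C)(C)C)c(OC)c3)[C@@H](CO[Si](C(C)C)(C(C)C)C(C)C)C2(C(=O)O)C(=O)OC)ccc1OCc1ccccc1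
F4 | step 2 | dimethyl 2-[(1R)-1-[3-methoxy-4-(pivaloyloxy)phenyl]-3-oxopropyl]propanedioate | COC(=O)C(C(=O)OC)[C@H](c1ccc(OC(=O)C(C)(C)C)c(OC)c1)CC=O
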